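The constant worth reading from the earlier runs is a concentration, if X leaves both by a first-order path and by a path to L that takes two X, as the higher L of blue than of green at the higher charge suggests.

| flask | X | remark | time |
|---|---|---|---|
| green | 0.20 M | run made earlier |  |
| blue | 0.31 M | run made earlier |  |
| flask | 0.14 M |  | 2.0 h |

| run | time / min | G / % | X / % | L / % |
|---|---|---|---|---|
| green | 20.0 | 4.2 | 56.9 | 26.7 |
| green | 40.0 | 11.3 | 36.2 | 36.7 |
| green | 60.0 | 17.4 | 26.3 | 40.0 |
| green | 80.0 | 22.9 | 19.5 | 42.1 |
| green | 90.0 | 24.6 | 16.1 | 43.9 |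
| green | 120 | 30.1 | 11.0 | 44.5 |
| blue | 20.0 | 4.4 | 49.4 | 35.5 |
| blue | 40.0 | 9.3 | 29.6 | 46.6 |
| blue | 60.0 | 14.7 | 20.3 | 50.1 |
| blue | 80.0 | 19.6 | 15.0 | 52.5 |
| blue | 90.0 | 21.8 | 13.4 | 52.9 |
| blue | 120 | 26.1 | 8.2 | 53.7 |

(readings scatter by 0.5 percentage points)

- a species is counted by the X in it: one L counts as two

- how much G the flask holds at 2.0 h, in percent of the X charged
- how much X the flask holds at 2.0 h, in percent of the X charged
- how much L the flask holds at 2.0 h, in percent of the X charged
- how much E the flask holds at 2.0 h, in percent of the X charged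

In its first 20.0 min, the green run makes 26.7% L against 16.4% of other things. At the mean [X] of that stretch, this reads 0.0964 M; blue reads 0.0985 M. Their mean, 0.0974 M, is my even concentration c, the [X] at which X goes to L as fast as to its other products, a selectivity factor with units.

The first setting is the charge. Integrating that split by hand, I reckon for the flask's 0.14 M 38.0% L once X is used up, less than the 45.6% I reckon for green. The readings go the same way: at 120 min, blue holds 53.7% L and green 44.5%.

The second setting is time. Counted in lifetimes of the first-order path, green has run 1.29 by 120 min and blue 1.30. Using that count at 2.0 h, I reckon for the flask X 13.4%, L 36.9% and 49.7% of other things, which c does not split.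

The forecast gives G 33.2%, X 13.2%, L 37.4% and E 16.2%, taking E from the balance, which “rises to about 15% and then falls slowly”.

The flask gives G 33.0%, X 13.7%, L 37.0% and E 7.14%, so the forecast's E is 9.1 percentage points too high; the flask also holds J 5.84% and Z 3.32%, and with E these make 16.3%.

    J ⇌ Z (K = 0.610, k = 2.80 × 10⁻⁴ s⁻¹)
    J ⇌ E (K = 1.40, k = 2.50 × 10⁻⁵ s⁻¹)
    X ⇌ J (K = 2.40, k = 2.00 × 10⁻⁴ s⁻¹)
    J → G (k = 5.10 × 10⁻⁴ s⁻¹)
    2 X → L (k = 9.50 × 10⁻⁴ L mol⁻¹ s⁻¹)
    Z ⇌ E (k = 9.50 × 10⁻⁴ s⁻¹)

At the charge, X's loss to L runs at 1.33 times its forward passage into J in this flask, and at 0.532 times in the neighbour charged with 0.056 M. From the X each holds at 2.0 h, c gives this flask 36.8% L against its 37.0%, and the neighbour 20.0% against its 20.1%.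

(The numbers in the tables are simulated with constants of no real substance; noise was put on by code.)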